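**Retrosynthetic overview**

1. The strategy rests on ring B (C5–C10) and its quaternary C10, whose oxygenated substituent C20 maps onto an exocyclic enol ether C10=C20H–OBn. Ring B is closed last among the carbocycles, at C9–C10, by a formate-terminated Heck cyclisation of a ring C enol triflate (C9) onto that ring A enol ether.
2. After it: hydrogen-atom-transfer reduction of C9=C11, debenzylation with C19→C20 lactonisation, oxidative demethylation, quinone reduction.
3. Before it: the C7–C8 bond joins the two preformed six-membered rings (ring C dienolate + ring A primary iodide); C8 is then methylated anti to the C14 arylmethyl group and the enone is reductively triflated.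
4. Ring C: p-cresol → quinol benzyl ether → copper-catalysed desymmetrising benzyl addition (C13 and C14). C13 is carried as the benzyl ether of the tertiary alcohol, so no isomerisable exocyclic alkene meets palladium hydride and no late hydration is needed.
5. Ring A: 3-oxocyclohexenecarboxylate → asymmetric conjugate methylation (C4) with intramolecular enolate alkylation through a 2-bromoethyl ester tether (C5, C6, C7) → Wittig enol ether → lactone opening. Ring order: A and C from commercial rings, then B (step 12), then the δ-lactone.

Key step: step 12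

Assumption: atoms carry the diterpenoid locants of the target (ring A C1–C5 and C10; ring B C5–C10; ring C C8, C9, C11–C14; C15 the benzylic CH2; C19 the lactone carbonyl; C20 the OCH2 on C10), β is the face of C20 and of the C8 methyl, and the antipode of each chiral ligand (steps 2 and 8) is taken to be the one that gives the configurations drawn.

**Route**

Step 1
Reactants: 1 methyl 3-oxocyclohex-1-ene-1-carboxylate; 2 2-bromoethanol
Product: 3 2-bromoethyl 3-oxocyclohex-1-ene-1-carboxylate
Conditions: 2 (5 equiv), Bu2SnO (10 mol%), PhMe, 110 °C, MeOH distilled off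
Reagents that add atoms: none
Why: Tin-catalysed transesterification is neutral, so the enone and the primary bromide should be untouched, and removal of methanol drives it; no stereocenter is formed.

Step 2
Reactants: 3 2-bromoethyl 3-oxocyclohex-1-ene-1-carboxylate
Product: 5 cis-fused keto δ-lactone 8a-methylhexahydro-1H-isochromene-1,5-dione (C19(=O)–O–C7 lactone; C10 ketone; H5 cis to the C4 methyl), via methylzinc enolate 4 (not isolated)
Conditions: Me2Zn (3 equiv), Cu(OTf)2 (2.5 mol%), chiral sulfonate-bearing imidazolinium salt (carbene precursor, 5 mol%), t-BuOMe, −30 °C; then HMPA, −30 → 40 °C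
Reagents that add atoms: dimethylzinc, C[Zn]C (CH3 in 5; Zn in 4 only)
Why: Copper-catalysed asymmetric conjugate addition of Me2Zn to this β-ester cyclohexenone class should set C4 under ligand control, and the HMPA-activated zinc enolate at C5 then displaces the tethered primary bromide (6-exo-tet, Michael-initiated ring closure); because the new bond must form perpendicular to the enolate plane and within reach of the C19 ester, C6 can only arrive cis to C19, which fixes C5 without equilibration.

Step 3
Reactants: 5 cis-fused keto δ-lactone
Product: 6 benzyl enol ether lactone 5-[(benzyloxy)methylidene]-8a-methyloctahydro-1H-isochromen-1-one (E/Z mixture at C10=C20)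
Conditions: BnOCH2PPh3Cl, KHMDS, THF, −78 → 0 °C; then 5, 0 → 25 °C
Reagents that add atoms: (benzyloxymethyl)triphenylphosphonium chloride, [Cl-].c1ccc(cc1)COC[P+](c1ccccc1)(c1ccccc1)c1ccccc1
Why: Wittig alkoxymethylenation: the non-stabilised ylide should olefinate the C10 ketone much faster than it attacks the hindered lactone carbonyl, C5–H (flanked by the quaternary C4) is not expected to enolise at low temperature, and the E/Z mixture is carried on because C20 is no longer stereogenic after step 12.

Step 4
Reactants: 6 benzyl enol ether lactone
Product: 8 methyl 3-[(benzyloxy)methylidene]-2-(2-hydroxyethyl)-1-methylcyclohexane-1-carboxylate (ester and hydroxyethyl cis), via lithium carboxylate 7 (not isolated)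
Conditions: LiOH·H2O, THF–H2O, 40 °C; concentrate; MeI, DMF, 25 °C
Reagents that add atoms: lithium hydroxide, [Li+].[OH-]; iodomethane, CI
Why: Saponification opens the lactone irreversibly and the hindered carboxylate is O-alkylated by MeI in DMF; no acid is used, so the enol ether should survive and C4/C5 are untouched.

Step 5
Reactants: 8 hydroxy ester
Product: 10 methyl 3-[(benzyloxy)methylidene]-2-(2-iodoethyl)-1-methylcyclohexane-1-carboxylate (ring A iodide; C7–I), via mesylate 9 (not isolated)
Conditions: MsCl, Et3N, CH2Cl2, 0 °C; then NaI, acetone, 40 °C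
Reagents that add atoms: sodium iodide, [Na+].[I-]; methanesulfonyl chloride, CS(=O)(=O)Cl (in 9 only)
Why: Mesylation and Finkelstein displacement turn the primary alcohol into the primary iodide under basic or neutral conditions that the enol ether tolerates.

Step 6
Reactants: 11 p-cresol
Product: 12 4-(benzyloxy)-4-methylcyclohexa-2,5-dien-1-one
Conditions: PhI(OAc)2, BnOH (10 equiv), CH2Cl2, 0 °C
Reagents that add atoms: benzyl alcohol, OCc1ccccc1
Why: Oxidative dearomatisation of a para-alkylphenol with PhI(OAc)2 lets the alcohol present capture the para position, giving the achiral quinol ether in which the future C13 already carries its methyl and protected oxygen.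

Step 7
Reactants: 13 2,5-dimethoxybenzyl bromide
Product: 15 (2,5-dimethoxybenzyl)[(trimethylsilyl)methyl]zinc (titrated solution), via (2,5-dimethoxybenzyl)zinc bromide 14 (not isolated)
Conditions: Zn dust (BrCH2CH2Br/TMSCl-activated, 1.5 equiv), THF, 0 °C, slow addition of 13; decant; Me3SiCH2Li (1.0 equiv, pentane), −78 → 0 °C; evaporate, PhMe, filter from LiBr
Reagents that add atoms: zinc, [Zn]; (trimethylsilyl)methyllithium, [Li]C[Si](C)(C)C
Why: Direct zinc insertion into a benzylic bromide at low temperature gives the benzylic zinc bromide with little Wurtz coupling, and Me3SiCH2Li then replaces bromide by the non-transferable trimethylsilylmethyl ligand, giving a halide-free mixed diorganozinc in which only the arylmethyl group is transferable; the solvent switch removes the lithium bromide that would erode selectivity in step 8.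

Step 8
Reactants: 12 4-(benzyloxy)-4-methylcyclohexa-2,5-dien-1-one; 15 (2,5-dimethoxybenzyl)[(trimethylsilyl)methyl]zinc
Product: 17 4-(benzyloxy)-5-(2,5-dimethoxybenzyl)-4-methylcyclohex-2-en-1-one (benzyloxy and arylmethyl cis; C13 and C14 of the target), via trimethylsilylmethylzinc dienolate 16 (not isolated)
Conditions: 15 (1.5 equiv), Cu(OTf)2 (3 mol%), (S,R,R)-binaphthol-derived bis(1-phenylethyl)amine phosphoramidite (6 mol%), PhMe, −25 °C; aq NH4Cl
Reagents that add atoms: none
Why: Proposed new method: a mixed benzylic (trimethylsilyl)methyl zinc reagent serves as nucleophile in a copper/phosphoramidite-catalysed enantioselective conjugate addition that desymmetrises the 4-alkoxy-4-methylcyclohexadienone; only the arylmethyl group should transmetalate to copper (the silylmethyl group is the established non-transferable ligand on zinc), and π-complexation of one enantiotopic enone arm, C–C bond formation at C14 through a formally trivalent copper intermediate and reductive elimination should place the arylmethyl group on the face of the smaller, coordinating benzyloxy group (anti to the C13 methyl) and leave the second enone intact; the closest known reactions are the copper/phosphoramidite additions of dialkylzincs to this dienone class, the conjugate additions of mixed alkyl(trimethylsilylmethyl)zincs to enones and the stoichiometric conjugate additions of benzylic zinc–copper reagents to enones.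

Step 9
Reactants: 17 ring C enone; 10 ring A iodide
Product: 19 C7–C8 coupled enone (C8–H; side chain trans to the C14 arylmethyl group), via lithium dienolate 18 (not isolated)
Conditions: LDA, THF, −78 °C; then 10, DMPU, −78 → −20 °C
Reagents that add atoms: lithium diisopropylamide, [Li+].CC(C)[N-]C(C)C (Li in 18 only)
Why: Enolate alkylation: the ketone can only be deprotonated at C8 (C11 is vinylic, C13 quaternary), and the α′-enolate displaces the unhindered primary iodide to form C7–C8; the chain should enter anti to the C14 substituent, which is inconsequential because C8 is enolised again in step 10.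

Step 10
Reactants: 19 C7–C8 coupled enone
Product: 21 C8-methylated enone (C8 methyl β; C7 chain cis to the C14 arylmethyl group), via lithium dienolate 20 (not isolated)
Conditions: LDA, THF–DMPU, −78 → −40 °C; MeI
Reagents that add atoms: iodomethane, CI; lithium diisopropylamide, [Li+].CC(C)[N-]C(C)C (Li in 20 only)
Why: Enolate methylation: C8–H is again the only acidic position, and MeI should attack the tetrasubstituted enolate anti to the pseudoaxial C14 arylmethyl group (1,2-induction in cyclohexanone enolate alkylation), which sets the quaternary C8 with its methyl β.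

Step 11
Reactants: 21 C8-methylated enone
Product: 23 enol triflate (cyclisation precursor; C9(OTf)=C11), via lithium enolate 22 (not isolated)
Conditions: LiBH(s-Bu)3, THF, −78 °C; then PhNTf2, −78 → 0 °C
Reagents that add atoms: N-phenylbis(trifluoromethanesulfonimide), FC(F)(F)S(=O)(=O)N(c1ccccc1)S(=O)(=O)C(F)(F)F; lithium tri-sec-butylborohydride, [Li+].CCC(C)[BH-](C(C)CC)C(C)CC (Li in 22 only)
Why: Reductive triflation: the bulky borohydride adds hydride 1,4 to the β-unsubstituted enone (1,2-attack is blocked by the quaternary C8) and the regiodefined C9(O)=C11 enolate is O-sulfonylated, while the hindered C19 ester and the enol ether should be left alone.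

Step 12
Reactants: 23 enol triflate
Product: 24 tricyclic 9(11)-ene with C10 benzyloxymethyl (C20 β; trans A/B)
Conditions: Pd(OAc)2 (10 mol%), PPh3 (20 mol%), LiCl (2 equiv), HCO2Na (1.5 equiv), DMF, 70 °C
Reagents that add atoms: none
Why: Zerovalent palladium inserts into the C9–OTf bond, chloride gives the neutral vinylpalladium chloride, and this adds syn across the exocyclic enol ether with C9 bonding to C10 and palladium to C20; the α-benzyloxy neopentyl palladium has no β-hydrogen (C10 is quaternary), so it exchanges chloride for formate, loses CO2 and reductively eliminates C20–H. The closest known reaction type is the formate-terminated (reductive) intramolecular Heck cyclisation used to build quaternary carbons, here with the less usual pairing of a vinyl triflate and an enol ether. Ring B is closed 6-exo-trig through a chair-like arrangement with the C5–C6 bond equatorial on ring A. The single new stereocenter, C10, is controlled by ring A: the axial C19 ester on C4 is syn-axial to the β (axial) trajectory at C10, so C9 should bond on the equatorial α side and C20 ends axial and β (trans A/B) from either enol ether isomer. The step needs ring closure to outrun hydride delivery to the vinylpalladium, and 6-exo to beat 7-endo closure. The first is served by the tether-enforced insertion and the low concentration of sparingly soluble HCO2Na; the second by ring size together with the neutral manifold, which favours carbon transfer to the enol ether carbon remote from oxygen.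

Step 13
Reactants: 24 tricyclic 9(11)-ene
Product: 25 saturated tricycle (H9 α; trans B/C)
Conditions: Mn(dpm)3 (10 mol%; dpm = dipivaloylmethanate), PhSiH3, t-BuOOH, i-PrOH, 25 °C
Reagents that add atoms: none
Why: Hydrogen-atom-transfer hydrogenation reduces the hindered C9=C11 bond that is expected to resist catalytic hydrogenation: a hydrogen atom adds to C11 and the tertiary C9 radical should take up hydrogen on the α face, opposite the axial C8 methyl and C10 CH2OBn, giving the thermodynamically preferred trans fusion while the benzyl ethers stay intact.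

Step 14
Reactants: 25 saturated tricycle
Product: 27 19,20-lactone with free C13 alcohol (hydroquinone dimethyl ether), via diol ester 26 (not isolated)
Conditions: H2 (1 atm), Pd(OH)2/C, EtOAc–MeOH, 25 °C; filter; DBU (0.2 equiv), PhMe, 80 °C
Reagents that add atoms: none
Why: Hydrogenolysis removes the primary C20 and the tertiary C13 benzyl ethers, and the freed axial C20 hydroxyl, 1,3-diaxial to the axial C19 ester, should close the bridging δ-lactone by base-catalysed transesterification without acid that could ionise the C13 alcohol.

Step 15
Reactants: 27 lactone dimethyl ether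
Product: 28 para-quinone
Conditions: (NH4)2Ce(NO3)6 (2.5 equiv), MeCN–H2O, 0 °C
Reagents that add atoms: water, O
Why: Oxidative demethylation of the 1,4-dimethoxyarene by single-electron oxidation with water as oxygen source should give the quinone without affecting the lactone or the tertiary alcohol if the reaction is kept cold and short.

Step 16
Reactants: 28 para-quinone
Product: 29 CNP0148621.1 (target)
Conditions: Na2S2O4, THF–H2O, 25 °C
Reagents that add atoms: none
Why: Dithionite reduction of the quinone to the hydroquinone is neutral, which avoids acid-promoted chromane formation with the C13 alcohol.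

**Compound list**

1 | methyl 3-oxocyclohex-1-ene-1-carboxylate | COC(=O)C1=CC(=O)CCC1 | starting material
2 | 2-bromoethanol | OCCBr | starting material
3 | 2-bromoethyl 3-oxocyclohex-1-ene-1-carboxylate | O=C1C=C(C(=O)OCCBr)CCC1 | intermediate
4 | methylzinc enolate (C5=C10) of 2-bromoethyl 1-methyl-3-oxocyclohexane-1-carboxylate, not isolated | C[Zn]OC1=C[C@@](C)(C(=O)OCCBr)CCC1 | intermediate
5 | cis-fused keto δ-lactone, 8a-methylhexahydro-1H-isochromene-1,5-dione | O1CC[C@@H]2C(=O)CCC[C@]2(C)C1=O | intermediate
6 | benzyl enol ether lactone, 5-[(benzyloxy)methylidene]-8a-methyloctahydro-1H-isochromen-1-one (E/Z) | O1CC[C@@H]2C(=COCc3ccccc3)CCC[C@]2(C)C1=O | intermediate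
7 | lithium 3-[(benzyloxy)methylidene]-2-(2-hydroxyethyl)-1-methylcyclohexane-1-carboxylate, not isolated | OCC[C@@H]1C(=COCc2ccccc2)CCC[C@]1(C)C(=O)[O-].[Li+] | intermediate
8 | methyl 3-[(benzyloxy)methylidene]-2-(2-hydroxyethyl)-1-methylcyclohexane-1-carboxylate (ester and hydroxyethyl cis) | OCC[C@@H]1C(=COCc2ccccc2)CCC[C@]1(C)C(=O)OC | intermediate
9 | mesylate of 8, not isolated | CS(=O)(=O)OCC[C@@H]1C(=COCc2ccccc2)CCC[C@]1(C)C(=O)OC | intermediate
10 | methyl 3-[(benzyloxy)methylidene]-2-(2-iodoethyl)-1-methylcyclohexane-1-carboxylate (ring A iodide) | ICC[C@@H]1C(=COCc2ccccc2)CCC[C@]1(C)C(=O)OC | intermediate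
11 | p-cresol | Cc1ccc(O)cc1 | starting material
12 | 4-(benzyloxy)-4-methylcyclohexa-2,5-dien-1-one | CC1(OCc2ccccc2)C=CC(=O)C=C1 | intermediate
13 | 2,5-dimethoxybenzyl bromide | COc1ccc(OC)c(CBr)c1 | starting material
14 | (2,5-dimethoxybenzyl)zinc bromide, not isolated | COc1ccc(OC)c(C[Zn]Br)c1 | intermediate
15 | (2,5-dimethoxybenzyl)[(trimethylsilyl)methyl]zinc | COc1ccc(OC)c(C[Zn]C[Si](C)(C)C)c1 | intermediate
16 | (trimethylsilylmethyl)zinc dienolate of 17, not isolated | C[Si](C)(C)C[Zn]OC1=C[C@@H](Cc2cc(OC)ccc2OC)[C@@](C)(OCc2ccccc2)C=C1 | intermediate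
17 | 4-(benzyloxy)-5-(2,5-dimethoxybenzyl)-4-methylcyclohex-2-en-1-one (benzyloxy and arylmethyl cis) | O=C1C=C[C@](C)(OCc2ccccc2)[C@H](Cc2cc(OC)ccc2OC)C1 | intermediate
18 | lithium dienolate (C8=C9) of 17, not isolated | [Li]OC1=C[C@@H](Cc2cc(OC)ccc2OC)[C@@](C)(OCc2ccccc2)C=C1 | intermediate
19 | C7–C8 coupled enone, C8–H, chain trans to the C14 arylmethyl group | [C@H]1(CC[C@@H]2C(=COCc3ccccc3)CCC[C@]2(C)C(=O)OC)C(=O)C=C[C@](C)(OCc3ccccc3)[C@@H]1Cc1cc(OC)ccc1OC | intermediate
20 | lithium dienolate (C8=C9) of 19, not isolated | [Li]OC1=C(CC[C@@H]2C(=COCc3ccccc3)CCC[C@]2(C)C(=O)OC)[C@@H](Cc2cc(OC)ccc2OC)[C@@](C)(OCc2ccccc2)C=C1 | intermediate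
21 | C8-methylated enone (C8 methyl β) | C[C@@]1(CC[C@@H]2C(=COCc4ccccc4)CCC[C@]2(C)C(=O)OC)C(=O)C=C[C@](C)(OCc5ccccc5)[C@@H]1Cc3cc(OC)ccc3OC | intermediate
22 | lithium enolate (C9=C11) from conjugate reduction of 21, not isolated | C[C@@]1(CC[C@@H]2C(=COCc4ccccc4)CCC[C@]2(C)C(=O)OC)C(O[Li])=CC[C@](C)(OCc5ccccc5)[C@@H]1Cc3cc(OC)ccc3OC | intermediate
23 | enol triflate, ring A enol ether linked by C6–C7 to ring C (cyclisation precursor) | C[C@@]1(CC[C@@H]2C(=COCc4ccccc4)CCC[C@]2(C)C(=O)OC)C(OS(=O)(=O)C(F)(F)F)=CC[C@](C)(OCc5ccccc5)[C@@H]1Cc3cc(OC)ccc3OC | intermediate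
24 | tricyclic 9(11)-ene with C10 benzyloxymethyl and C13 benzyloxy | C[C@@]12CC[C@@H]3[C@](COCc4ccccc4)(CCC[C@]3(C)C(=O)OC)C1=CC[C@](C)(OCc5ccccc5)[C@@H]2Cc1cc(OC)ccc1OC | intermediate
25 | saturated tricycle, H9 α | C[C@@]12CC[C@@H]3[C@](COCc4ccccc4)(CCC[C@]3(C)C(=O)OC)[C@H]1CC[C@](C)(OCc5ccccc5)[C@@H]2Cc1cc(OC)ccc1OC | intermediate
26 | C20/C13 diol methyl ester, not isolated | C[C@@]12CC[C@@H]3[C@](CO)(CCC[C@]3(C)C(=O)OC)[C@H]1CC[C@](C)(O)[C@@H]2Cc1cc(OC)ccc1OC | intermediate
27 | 19,20-lactone, hydroquinone dimethyl ether | C[C@@]12CC[C@@H]3[C@]4(CCC[C@]3(C)C(=O)OC4)[C@H]1CC[C@](C)(O)[C@@H]2Cc1cc(OC)ccc1OC | intermediate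
28 | para-quinone | C[C@@]12CC[C@@H]3[C@]4(CCC[C@]3(C)C(=O)OC4)[C@H]1CC[C@](C)(O)[C@@H]2CC1=CC(=O)C=CC1=O | intermediate
29 | CNP0148621.1 | C[C@@]12CC[C@@H]3[C@]4(CCC[C@]3(C)C(=O)OC4)[C@H]1CC[C@](C)(O)[C@@H]2Cc1cc(O)ccc1O | target

**Totals**

Total step count: 16. Longest linear sequence: 13 steps (1–5, then 9–16).

**Steps most likely to fail**

Step 8 (proposed new method). The benzylic group may transfer sluggishly from zinc to copper or homocouple; the silylmethyl group may not remain a spectator; addition may go 1,2; and selection between the two enone arms or between the faces syn and anti to the benzyloxy group may be poor. The fallback uses known chemistry, sets out from 13 and returns at 17. Commercial 1,4-dioxaspiro[4.5]decan-8-one is condensed with SAMP to the hydrazone F1. Deprotonation with LDA and alkylation with 13 should give the arylmethylated hydrazone F2, in the sense known for SAMP hydrazones of cyclohexanones. Ozonolysis releases the ketone 7-(2,5-dimethoxybenzyl)-1,4-dioxaspiro[4.5]decan-8-one F3. Kinetic deprotonation at the CH2 remote from the substituted methine with TMSCl trapping gives the silyl enol ether F4, and Saegusa–Ito oxidation with Pd(OAc)2 gives the enone F5. MeLi/CeCl3 adds 1,2 anti to the neighbouring arylmethyl group to give the tertiary allylic alcohol F6 (OH cis to arylmethyl), which KH/BnBr converts into the benzyl ether F7. Mild aqueous acid (PPTS, acetone–water) unmasks the C9 ketone, which is then conjugated with C11=C12, i.e. 17.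

Step 12. Hydride may be delivered to the vinylpalladium before ring closure; the neopentyl palladium may be captured by the adjacent C9=C11 bond (3-exo closure) before formate reduces it; or facial selectivity at C10 may be poor. The fallback changes the bond-forming manifold to a tin hydride-mediated vinyl radical cyclisation, sets out from 23 and returns at 24. [Cp*Ru(MeCN)3]OTf-catalysed exchange with LiI converts the triflate into the vinyl iodide F8. Slow addition of Bu3SnH/AIBN in benzene at 80 °C generates the C9 vinyl radical, which adds 6-exo to C10 (the enol ether carbon remote from oxygen); the α-alkoxy radical at C20 is reduced by the stannane to give 24, with the same ring A control of the C10 configuration.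

Step 9. Displacement at the hindered C8 enolate may be slow, allowing proton transfer between enolate and product, O-alkylation, or loss of HI from 10. The fallback replaces the substitution by an aldol condensation and reductive methylation, sets out from 8 and returns at 20 (then step 10 as written, to 21). Dess–Martin oxidation of 8 gives the ring A aldehyde F9. Its aldol addition to enolate 18 at −78 °C gives the β-hydroxy ketone F10, and dehydration with the Burgess reagent gives the cross-conjugated dienone F11 (C7=C8). LiBH(s-Bu)3 should add hydride to C7 of the s-cis exocyclic enone in preference to the ring enone and so generate the same lithium dienolate 20, which is methylated with MeI.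

**Further compounds**

F1 | step 8 | SAMP hydrazone of 1,4-dioxaspiro[4.5]decan-8-one | COC[C@@H]1CCCN1N=C1CCC2(CC1)OCCO2
F2 | step 8 | arylmethylated SAMP hydrazone (C14 set) | COC[C@@H]1CCCN1N=C1CCC2(OCCO2)C[C@H]1Cc1cc(OC)ccc1OC
F3 | step 8 | 7-(2,5-dimethoxybenzyl)-1,4-dioxaspiro[4.5]decan-8-one | O=C1CCC2(OCCO2)C[C@H]1Cc1cc(OC)ccc1OC
F4 | step 8 | trimethylsilyl enol ether of F3 (double bond away from the arylmethyl group) | C[Si](C)(C)OC1=CCC2(OCCO2)C[C@H]1Cc1cc(OC)ccc1OC
F5 | step 8 | 7-(2,5-dimethoxybenzyl)-1,4-dioxaspiro[4.5]dec-9-en-8-one | O=C1C=CC2(OCCO2)C[C@H]1Cc1cc(OC)ccc1OC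
F6 | step 8 | 7-(2,5-dimethoxybenzyl)-8-methyl-1,4-dioxaspiro[4.5]dec-9-en-8-ol (OH cis to arylmethyl) | C[C@]1(O)C=CC2(OCCO2)C[C@H]1Cc1cc(OC)ccc1OC
F7 | step 8 | benzyl ether of F6 | C[C@]1(OCc2ccccc2)C=CC3(OCCO3)C[C@H]1Cc1cc(OC)ccc1OC
F8 | step 12 | vinyl iodide analogue of 23 (C9–I) | C[C@@]1(CC[C@@H]2C(=COCc4ccccc4)CCC[C@]2(C)C(=O)OC)C(I)=CC[C@](C)(OCc5ccccc5)[C@@H]1Cc3cc(OC)ccc3OC
F9 | step 9 | methyl 3-[(benzyloxy)methylidene]-1-methyl-2-(2-oxoethyl)cyclohexane-1-carboxylate | O=CC[C@@H]1C(=COCc2ccccc2)CCC[C@]1(C)C(=O)OC
F10 | step 9 | aldol adduct of 18 and F9 (mixture at C7 and C8) | OC(C[C@@H]1C(=COCc2ccccc2)CCC[C@]1(C)C(=O)OC)C1C(=O)C=C[C@](C)(OCc2ccccc2)[C@@H]1Cc1cc(OC)ccc1OC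
F11 | step 9 | cross-conjugated dienone with exocyclic C7=C8 | O=C1C=C[C@](C)(OCc2ccccc2)[C@H](Cc2cc(OC)ccc2OC)C1=CC[C@@H]1C(=COCc2ccccc2)CCC[C@]1(C)C(=O)OC
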